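**Retrosynthetic overview**

- The target comes from its tetra-O-methyl precursor, in which one BBr3 step removes the three aryl methyl ethers and the C3 methyl ester; that precursor comes from a lactol acetal whose masked aldehyde carbon becomes the C1' carboxyl.
- The C4–C1' bond comes from a decarboxylative radical conjugate addition of an isochromanone-4-carboxylic acid to (5S)-5-(d-menthyloxy)butenolide, used as a chiral fumarate surrogate. This step fixes C4 (anti to the C3 ester) and C1' (anti to the menthyloxy group).
- The lactone ring is the only ring made (the arene is bought). It comes from 5,6,7-trimethoxyhomophthalic anhydride and methyl glyoxylate: C3–C4 and O2–C1 form in one catalytic asymmetric operation that sets C3 and frees a carboxyl on C4, which serves as a traceless radical handle.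
- The anhydride comes from the homophthalic acid, made by copper-catalysed arylation of diethyl malonate with 2-bromo-3,4,5-trimethoxybenzoic acid; the butenolide comes from furfural and (+)-menthol.
- Feature used (isochromanone numbering: C1 lactone carbonyl, O2, C3, C4, C4a–C8a; C1' is the succinate CH on C4): the lactone ring is a homophthalate unit (C1, C8a, C4a, C4) closed by a glyoxylate C3–O2 unit, and C4 carries exactly one further carbon substituent, C1'.

Key step: step 4

Assumption: the sense of induction of cinchona squaramides with glyoxylate cannot be predicted with certainty; the quinidine-derived catalyst is written, and if it delivers the (3R) series its quinine-derived pseudoenantiomer is used instead with nothing else changed.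

**Route**

Step 1
Reactants: 1 2-bromo-3,4,5-trimethoxybenzoic acid; 2 diethyl malonate
Product: 3 2-(1,3-diethoxy-1,3-dioxopropan-2-yl)-3,4,5-trimethoxybenzoic acid
Conditions: NaH (3 equiv), CuBr (10 mol%), diethyl malonate as solvent, 80 °C; then aq. HCl
Reagents that add atoms: none
Why: Hurtley reaction, in which the sodium carboxylate ortho to bromine holds the copper from CuBr next to the C–Br bond so that the malonate anion should displace bromide at moderate temperature even on this electron-rich ring; no stereocentre is formed.

Step 2
Reactants: 3 2-(1,3-diethoxy-1,3-dioxopropan-2-yl)-3,4,5-trimethoxybenzoic acid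
Product: 5 2-(carboxymethyl)-3,4,5-trimethoxybenzoic acid, via arylmalonic triacid 4 (not isolated)
Conditions: NaOH, H2O/EtOH, reflux; then conc. HCl to pH 1, 90 °C
Reagents that add atoms: sodium hydroxide, [Na+].[OH-]
Why: Saponification of both esters followed by thermal decarboxylation of the arylmalonic acid (end of a malonic ester synthesis) should leave the benzoic acid and the three aryl methyl ethers untouched.

Step 3
Reactants: 5 2-(carboxymethyl)-3,4,5-trimethoxybenzoic acid
Product: 6 5,6,7-trimethoxyisochromane-1,3-dione
Conditions: Ac2O, toluene, reflux; evaporate, crystallise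
Reagents that add atoms: none
Why: Cyclodehydration through the mixed acetic anhydride closes the unstrained six-membered cyclic anhydride, the standard preparation of homophthalic anhydrides, and the absence of base avoids self-condensation at C4.

Step 4
Reactants: 6 5,6,7-trimethoxyisochromane-1,3-dione; 7 methyl glyoxylate (monomer, freshly distilled from P2O5)
Product: 8 (3S,4S)-3-(methoxycarbonyl)-5,6,7-trimethoxy-1-oxo-3,4-dihydro-1H-isochromene-4-carboxylic acid (trans)
Conditions: squaramide from 9-amino-9-deoxy-epi-quinidine and 3,5-bis(trifluoromethyl)aniline (5 mol%), MTBE, −30 °C; 1 M HCl wash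
Reagents that add atoms: none
Why: The quinuclidine nitrogen of the catalyst deprotonates the anhydride at C4 (benzylic and alpha to a carbonyl) while the squaramide N–H bonds hold methyl glyoxylate by its formyl oxygen, and the ion-paired enolate adds to the aldehyde carbon to form C3–C4. The C3 alkoxide then attacks the aryl-bound anhydride carbonyl C1 in a 6-exo-trig acyl transfer, which closes the lactone ring and releases the other anhydride carbonyl as the carboxylate on C4; this is the known organocatalytic asymmetric formal [4+2] cycloaddition of homophthalic anhydrides with aldehydes, the aldehyde counterpart of the Castagnoli–Cushman reaction. C3 is set by the catalyst, which presents one enantiotopic face of the hydrogen-bonded aldehyde to the enolate; C4 is set trans to C3 in the same organised transition state, but it is erased in step 7 and needs no control. The step therefore needs enantiofacial control at C3, attack at the formyl and not the ester carbonyl of 7 (secured by the far higher electrophilicity of the aldehyde), and lactonisation onto C1 and not onto the carbonyl attached to C4 (which would give a four-membered ring). Because glyoxylate is more electrophilic than the aldehydes normally used, monomeric 7 and low temperature are chosen to keep the uncatalysed background addition slow.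

Step 5
Reactants: 9 furfural
Product: 10 5-hydroxyfuran-2(5H)-one (racemic)
Conditions: O2, rose bengal (cat.), MeOH, visible light, rt
Reagents that add atoms: dioxygen, O=O
Why: Dye-sensitised photooxygenation of a furan, in which singlet oxygen adds across C2 and C5 in a [4+2] cycloaddition and methanolysis of the endoperoxide expels the formyl carbon as methyl formate to leave the hydroxybutenolide.

Step 6
Reactants: 10 5-hydroxyfuran-2(5H)-one; 11 (1S,2R,5S)-(+)-menthol
Product: 12 (5S)-5-{[(1S,2R,5S)-5-methyl-2-(propan-2-yl)cyclohexyl]oxy}furan-2(5H)-one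
Conditions: CSA (5 mol%), toluene, reflux, Dean–Stark; crystallisation from hexane, mother liquor re-equilibrated with CSA
Reagents that add atoms: none
Why: Acid-catalysed acetalisation of the pseudo-acid gives both C5 epimers, which interconvert under acid while the (5S) epimer crystallises (crystallisation-induced diastereomer transformation, the mirror image of the established l-menthol case), so C5 is set by the menthyl group under thermodynamic and lattice control.

Step 7
Reactants: 8 (3S,4S)-3-(methoxycarbonyl)-5,6,7-trimethoxy-1-oxo-3,4-dihydro-1H-isochromene-4-carboxylic acid; 12 (5S)-5-{[(1S,2R,5S)-5-methyl-2-(propan-2-yl)cyclohexyl]oxy}furan-2(5H)-one (2 equiv)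
Product: 13 methyl (3S,4S)-5,6,7-trimethoxy-4-[(2S,3R)-2-{[(1S,2R,5S)-5-methyl-2-(propan-2-yl)cyclohexyl]oxy}-5-oxooxolan-3-yl]-1-oxo-3,4-dihydro-1H-isochromene-3-carboxylate
Conditions: Ir[dF(CF3)ppy]2(dtbbpy)PF6 (2 mol%), K2HPO4 (1.2 equiv), DMF, 450 nm LEDs, rt, degassed
Reagents that add atoms: none
Why: Photoredox decarboxylative Giese reaction, in which the excited iridium photocatalyst oxidises the carboxylate of 8, loss of CO2 gives the planar C4 benzylic radical, and this adds to the β-carbon of butenolide 12 before reduction and protonation of the α-acyl radical; the new bond should form on the ring face anti to the C3 ester (C4 trans to C3, whatever the C4 configuration of 8) and on the butenolide face anti to the C5 menthyloxy group (C1' R).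

Step 8
Reactants: 13 methyl (3S,4S)-5,6,7-trimethoxy-4-[(2S,3R)-2-{[(1S,2R,5S)-5-methyl-2-(propan-2-yl)cyclohexyl]oxy}-5-oxooxolan-3-yl]-1-oxo-3,4-dihydro-1H-isochromene-3-carboxylate
Product: 15 (2R)-2-[(3S,4S)-3-(methoxycarbonyl)-5,6,7-trimethoxy-1-oxo-3,4-dihydro-1H-isochromen-4-yl]butanedioic acid, via lactol 14 (not isolated)
Conditions: TFA/H2O (4:1), 45 °C; evaporate; then NaClO2, NaH2PO4, 2-methyl-2-butene, t-BuOH/H2O, rt
Reagents that add atoms: water, O; sodium chlorite, [Na+].[O-]Cl=O
Why: Aqueous acid hydrolysis of the acylal-type acetal releases menthol and the lactol, whose open aldehyde form is oxidised to the acid under buffered Pinnick conditions; the C1' centre beside the masked aldehyde should not enolise in this acidic, mostly ring-closed state, and 2-methyl-2-butene keeps hypochlorous acid away from the electron-rich arene.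

Step 9
Reactants: 15 (2R)-2-[(3S,4S)-3-(methoxycarbonyl)-5,6,7-trimethoxy-1-oxo-3,4-dihydro-1H-isochromen-4-yl]butanedioic acid
Product: 16 (2R)-2-[(3S,4S)-3-carboxy-5,6,7-trihydroxy-1-oxo-3,4-dihydro-1H-isochromen-4-yl]butanedioic acid
Conditions: BBr3 (12 equiv), CH2Cl2, −78 °C to rt; then H2O, 0 °C; then 1 M HCl, 50 °C; reversed-phase chromatography
Reagents that add atoms: none
Why: Lewis acid-mediated ether and ester cleavage, in which BBr3 binds each methoxy and ester oxygen and bromide removes the methyl group by SN2 attack as bromomethane, while the aryl lactone (its alkyl carbon C3 is secondary and deactivated by the adjacent carbonyl) and the three stereocentres, none of which enolises under acid, should survive, and the warm dilute acid finish hydrolyses borates and any residual methyl ester.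

**Compound list**

1 | 2-bromo-3,4,5-trimethoxybenzoic acid | COc1cc(C(=O)O)c(Br)c(OC)c1OC | starting material
2 | diethyl malonate | CCOC(=O)CC(=O)OCC | starting material
3 | 2-(1,3-diethoxy-1,3-dioxopropan-2-yl)-3,4,5-trimethoxybenzoic acid | CCOC(=O)C(C(=O)OCC)c1c(OC)c(OC)c(OC)cc1C(=O)O | intermediate
4 | 2-(6-carboxy-2,3,4-trimethoxyphenyl)propanedioic acid | OC(=O)C(C(=O)O)c1c(OC)c(OC)c(OC)cc1C(=O)O | intermediate
5 | 2-(carboxymethyl)-3,4,5-trimethoxybenzoic acid | OC(=O)Cc1c(OC)c(OC)c(OC)cc1C(=O)O | intermediate
6 | 5,6,7-trimethoxyisochromane-1,3-dione | O=C1Cc2c(cc(OC)c(OC)c2OC)C(=O)O1 | intermediate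
7 | methyl glyoxylate | COC(=O)C=O | starting material
8 | (3S,4S)-3-(methoxycarbonyl)-5,6,7-trimethoxy-1-oxo-3,4-dihydro-1H-isochromene-4-carboxylic acid | OC(=O)[C@H]1c2c(cc(OC)c(OC)c2OC)C(=O)O[C@@H]1C(=O)OC | intermediate
9 | furfural | O=Cc1ccco1 | starting material
10 | 5-hydroxyfuran-2(5H)-one (racemic) | O=C1C=CC(O)O1 | intermediate
11 | (1S,2R,5S)-(+)-menthol | O[C@H]1C[C@@H](C)CC[C@@H]1C(C)C | starting material
12 | (5S)-5-{[(1S,2R,5S)-5-methyl-2-(propan-2-yl)cyclohexyl]oxy}furan-2(5H)-one | O=C1C=C[C@@H](O[C@H]2C[C@@H](C)CC[C@@H]2C(C)C)O1 | intermediate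
13 | methyl (3S,4S)-5,6,7-trimethoxy-4-[(2S,3R)-2-{[(1S,2R,5S)-5-methyl-2-(propan-2-yl)cyclohexyl]oxy}-5-oxooxolan-3-yl]-1-oxo-3,4-dihydro-1H-isochromene-3-carboxylate | O=C3C[C@@H]([C@@H](O[C@H]4C[C@@H](C)CC[C@@H]4C(C)C)O3)[C@H]1c2c(cc(OC)c(OC)c2OC)C(=O)O[C@@H]1C(=O)OC | intermediate
14 | methyl (3S,4S)-4-[(3R)-2-hydroxy-5-oxooxolan-3-yl]-5,6,7-trimethoxy-1-oxo-3,4-dihydro-1H-isochromene-3-carboxylate (both anomers) | O=C3C[C@@H](C(O)O3)[C@H]1c2c(cc(OC)c(OC)c2OC)C(=O)O[C@@H]1C(=O)OC | intermediate
15 | (2R)-2-[(3S,4S)-3-(methoxycarbonyl)-5,6,7-trimethoxy-1-oxo-3,4-dihydro-1H-isochromen-4-yl]butanedioic acid | O=C(O)C[C@@H](C(=O)O)[C@H]1c2c(cc(OC)c(OC)c2OC)C(=O)O[C@@H]1C(=O)OC | intermediate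
16 | (2R)-2-[(3S,4S)-3-carboxy-5,6,7-trihydroxy-1-oxo-3,4-dihydro-1H-isochromen-4-yl]butanedioic acid | O=C(O)C[C@@H](C(=O)O)[C@H]1c2c(cc(O)c(O)c2O)C(=O)O[C@@H]1C(=O)O | target

**Step count and risks**

Total steps: 9. Longest linear sequence: 7 (steps 1, 2, 3, 4, 7, 8, 9); steps 5 and 6 form a two-step side branch to the acceptor 12.

Steps most likely to fail:

1. Step 7. The stabilised and hindered C4 benzylic radical may add to the butenolide more slowly than it dimerises, is oxidised further to the isocoumarin, or is reduced and protonated (hydrodecarboxylation); facial control at C4 could also be incomplete. The fallback sets out from 8 and rejoins the route at 16. The same photoredox decarboxylation is run with dimethyl fumarate (3 equiv), a doubly activated and unhindered acceptor. It should give dimethyl (2R)-2-[(3S,4S)-3-(methoxycarbonyl)-5,6,7-trimethoxy-1-oxo-3,4-dihydro-1H-isochromen-4-yl]butanedioate F1 together with its (2S) epimer F2, because C1' is then under substrate control only. The epimers are separated by preparative HPLC, and F1 is treated with BBr3 under the conditions of step 9 (six methyl groups to remove) to give 16 directly, by-passing 13 and 15.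

2. Step 4. Uncatalysed addition of the enolised anhydride to the very electrophilic glyoxylate may compete with the catalyst-bound pathway and erode the enantiofacial selectivity at C3, and hydrated or oligomerised glyoxylate may react sluggishly so that self-condensation of the anhydride takes over. The fallback sets out from 6 (with 7) and rejoins at 8; it replaces asymmetric catalysis by classical resolution. The annulation is run with i-Pr2NEt (10 mol%) in CH2Cl2 at rt to give the racemic trans-3-(methoxycarbonyl)-5,6,7-trimethoxy-1-oxo-3,4-dihydro-1H-isochromene-4-carboxylic acid F3. This is combined with 1-phenylethylamine in EtOAc/EtOH, and the 1-phenylethylammonium salt of the (3S,4S) acid F4 is obtained by fractional crystallisation; the amine enantiomer is chosen so that this salt is the less soluble one. Partition between EtOAc and 1 M HCl returns 8.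

3. Step 1. At a bromide flanked by a carboxylate and a methoxy group on an electron-rich ring, hydrodebromination may outrun C-arylation. The fallback sets out from 1 and rejoins at 5; it moves the coupling from copper to palladium on the ester. Treatment of 1 with MeI and K2CO3 in DMF gives methyl 2-bromo-3,4,5-trimethoxybenzoate F5. Palladium-catalysed arylation of diethyl malonate 2 (Pd(dba)2, P(t-Bu)3, K3PO4, toluene, 70 °C) then gives diethyl 2-[6-(methoxycarbonyl)-2,3,4-trimethoxyphenyl]propanedioate F6. Saponification with NaOH followed by acidification and heating, as in step 2, leads through triacid 4 to 5.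

**Further compounds**

F1 | step 7 | dimethyl (2R)-2-[(3S,4S)-3-(methoxycarbonyl)-5,6,7-trimethoxy-1-oxo-3,4-dihydro-1H-isochromen-4-yl]butanedioate | COC(=O)C[C@@H](C(=O)OC)[C@H]1c2c(cc(OC)c(OC)c2OC)C(=O)O[C@@H]1C(=O)OC
F2 | step 7 | dimethyl (2S)-2-[(3S,4S)-3-(methoxycarbonyl)-5,6,7-trimethoxy-1-oxo-3,4-dihydro-1H-isochromen-4-yl]butanedioate | COC(=O)C[C@H](C(=O)OC)[C@H]1c2c(cc(OC)c(OC)c2OC)C(=O)O[C@@H]1C(=O)OC
F3 | step 4 | racemic trans-3-(methoxycarbonyl)-5,6,7-trimethoxy-1-oxo-3,4-dihydro-1H-isochromene-4-carboxylic acid | OC(=O)[C@H]1c2c(cc(OC)c(OC)c2OC)C(=O)O[C@@H]1C(=O)OC.OC(=O)[C@@H]1c2c(cc(OC)c(OC)c2OC)C(=O)O[C@H]1C(=O)OC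
F4 | step 4 | 1-phenylethylammonium (3S,4S)-3-(methoxycarbonyl)-5,6,7-trimethoxy-1-oxo-3,4-dihydro-1H-isochromene-4-carboxylate (one amine enantiomer, whose configuration the SMILES omits) | [O-]C(=O)[C@H]1c2c(cc(OC)c(OC)c2OC)C(=O)O[C@@H]1C(=O)OC.CC([NH3+])c1ccccc1
F5 | step 1 | methyl 2-bromo-3,4,5-trimethoxybenzoate | COC(=O)c1cc(OC)c(OC)c(OC)c1Br
F6 | step 1 | diethyl 2-[6-(methoxycarbonyl)-2,3,4-trimethoxyphenyl]propanedioate | CCOC(=O)C(C(=O)OCC)c1c(OC)c(OC)c(OC)cc1C(=O)OC
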